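The route is built on cutting the oxolane (O1, C2 aryl, C3, C4, C5; target numbering is used throughout) at C2–C3 and C4–C5. The C2–O1–C5 unit is traced back to an aryl carbonyl ylide assembled from O-benzylvanillin and one extra methylene. The C3–C4 bond, which carries the two cis carbon substituents, is traced back to the alkene of a butenolide. A single fluoride-triggered (3+2) cycloaddition of the ylide, released from a racemic α-chloro (trimethylsilyl)methyl ether, to (5S)-5-(d-menthyloxy)-2(5H)-furanone closes the oxolane, makes both C–C bonds and sets C2, C3 and C4. The lactone carbonyl later becomes the C3 CH2O-isovalerate and the acetal carbon the C4 benzyl group.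

Key step: step 4

Assumption: 1-(benzyloxy)-4-bromo-2-methoxybenzene (13) is purchased; it is otherwise one O-benzylation away from 4-bromo-2-methoxyphenol.

Remark on the precursor: the phenol of the ylide partner stays a benzyl ether, which tolerates dry HCl and fluoride, keeps the aryl group electron-rich for regiocontrol and leaves in the last step; 9 is used crude, racemic and in excess.

Step 1
Reactants: 1 furfural (furan-2-carbaldehyde)
Product: 3 5-hydroxy-2(5H)-furanone (racemic pseudo-acid), via furfural endoperoxide 2 (not isolated)
Conditions: O2, hν (visible light), cat. rose bengal (disodium tetrachlorotetraiodofluorescein), MeOH, 20 °C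
Reagents that add atoms: dioxygen, O=O
Why: Dye-sensitized singlet oxygen should add across the furan diene in a (4+2) cycloaddition (furan photooxygenation) to give endoperoxide 2, which methanol cleaves with loss of the formyl carbon as methyl formate to leave pseudo-acid 3; 3 is racemic and no stereocentre needs control.

Step 2
Reactants: 3 5-hydroxy-2(5H)-furanone; 4 (+)-menthol [(1S,2R,5S)-2-isopropyl-5-methylcyclohexanol]
Product: 6 (5S)-5-(d-menthyloxy)-2(5H)-furanone, via (5R)-acetal epimer 5 (not isolated)
Conditions: cat. camphorsulfonic acid, toluene, reflux with azeotropic removal of water; crystallization from petroleum ether at −20 °C; mother liquor re-equilibrated with cat. p-toluenesulfonic acid and crystallized again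
Reagents that add atoms: none
Why: Acid-catalysed acetalization of the pseudo-acid (Fischer-type glycosidation) should give both C5 epimers, which interconvert under acid through the ring oxocarbenium ion, so crystallization of 6 with re-equilibration of epimer 5 sets C5 as S, mirroring the established behaviour of the (−)-menthol series.

Step 3
Reactants: 7 O-benzylvanillin [4-(benzyloxy)-3-methoxybenzaldehyde]; 8 (trimethylsilyl)methanol
Product: 9 racemic α-chloro ether {[(4-benzyloxy-3-methoxyphenyl)(chloro)methoxy]methyl}trimethylsilane
Conditions: dry HCl (g), MgSO4, CH2Cl2, −20 → 0 °C; filtered, evaporated, used crude at once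
Reagents that add atoms: hydrogen chloride, Cl
Why: Hemiacetal formation and chloride substitution under anhydrous HCl (α-chloro ether synthesis from aldehyde, alcohol and HCl) should give 9, whose benzyl ether and C–Si bond tolerate cold dry HCl; the new stereocentre is racemic and disappears in the ylide.

Step 4
Reactants: 9 racemic α-chloro ether (2 equiv); 6 (5S)-5-(d-menthyloxy)-2(5H)-furanone
Product: 11 cycloadduct (3S,3aR,6S,6aS)-6-[4-(benzyloxy)-3-methoxyphenyl]-3-[(1S,2R,5S)-menthyloxy]tetrahydro-1H,3H-furo[3,4-c]furan-1-one, via aryl carbonyl ylide 10 (not isolated)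
Conditions: CsF (3 equiv, dried), MeCN, rt; 9 added slowly to 6 and CsF
Reagents that add atoms: none
Why: Ionization of the C–Cl bond of 9 gives an oxocarbenium ion stabilized by the aryl group, and attack of fluoride on silicon then frees the CH2 carbanion (net 1,3-elimination) to give ylide 10, which should add across the alkene of 6 in a concerted (3+2) cycloaddition that makes C2–C3 and C4–C5 together. The closest known reaction type is the fluoride-induced generation of non-stabilized carbonyl ylides from α-chloroalkyl (trimethylsilyl)methyl ethers and their cycloaddition to electron-poor alkenes. Ring closure is this intermolecular (3+2) cycloaddition itself: both bonds are made on the same face of the ring alkene, so the oxolane is cis-fused to the lactone and the arms on C3 and C4 end up cis. C4 and C3 are set by approach anti to the menthyloxy group on the adjacent acetal carbon, the facial bias this auxiliary exerts on dipoles and dienes, and C2 is set by the exo transition state of the E-ylide, in which the aryl group turns away from the lactone ring and ends trans to the C3 carbonyl arm. The required regiochemistry (CH2 terminus to the β-carbon) is secured by the electron-rich 4-benzyloxy-3-methoxyphenyl group, which holds the oxocarbenium character at the benzylic carbon and the larger HOMO coefficient at CH2, matching the large LUMO coefficient at the butenolide β-carbon, and by sterics, since the small terminus goes next to the acetal carbon. Slow addition of 9 keeps the ylide dilute against oxirane closure and dimerization.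

Step 5
Reactants: 11 cycloadduct
Product: 12 cis-fused lactol (3aR,6S,6aS)-6-[4-(benzyloxy)-3-methoxyphenyl]-3-hydroxytetrahydro-1H,3H-furo[3,4-c]furan-1-one (both C3 anomers)
Conditions: 2 M aq. HCl–1,4-dioxane (1:3), 60 °C
Reagents that add atoms: water, O
Why: Acid-catalysed hydrolysis of the lactone acetal (pseudo-ester hydrolysis) should release menthol and leave lactol 12, whose closed form shields the C4 α-centre of the masked aldehyde from epimerization, while the C2–O1 benzylic ether, deactivated by the neighbouring lactone carbonyl, can at worst ionize reversibly toward the exo-aryl isomer already present.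

Step 6
Reactants: 12 lactol; 13 1-(benzyloxy)-4-bromo-2-methoxybenzene
Product: 16 γ-aryl lactone (3aR,6S,6aS)-3,6-bis[4-(benzyloxy)-3-methoxyphenyl]tetrahydro-1H,3H-furo[3,4-c]furan-1-one (both C3 epimers), via arylmagnesium bromide 14 (not isolated), via hydroxy acid 15 (not isolated)
Conditions: 13, Mg, THF, rt; 12 added to 14 (2.5 equiv), THF, −78 → 0 °C; then 1 M aq. HCl, rt
Reagents that add atoms: none
Why: In this Grignard addition to a pseudo-acid, one equivalent of 14 deprotonates and opens the lactol, a second adds to the aldehyde faster than it enolizes at −78 °C, and acidification lets hydroxy acid 15 close to the cis-fused γ-lactone; the configuration of the new benzylic carbon is immaterial because it becomes CH2 in step 9.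

Step 7
Reactants: 16 γ-aryl lactone
Product: 17 diol [(2S,3R,4R)-2-[4-(benzyloxy)-3-methoxyphenyl]-4-{[4-(benzyloxy)-3-methoxyphenyl](hydroxy)methyl}oxolan-3-yl]methanol (both carbinol epimers)
Conditions: LiAlH4, THF, 0 °C → rt; H2O then aq. NaOH work-up
Reagents that add atoms: none
Why: LiAlH4 reduction of a lactone to the 1,4-diol should leave benzyl ethers, oxolane and all ring stereocentres untouched, and the basic work-up avoids the acid that would cyclize the diol to a furofuran.

Step 8
Reactants: 17 diol
Product: 18 bis(isovalerate) of 17 [primary and benzylic 3-methylbutanoate; (2S,3R,4R), both benzylic epimers]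
Conditions: isovaleric anhydride (3 equiv), Et3N, cat. 4-(dimethylamino)pyridine, CH2Cl2, 0 °C → rt
Reagents that add atoms: isovaleric anhydride (3-methylbutanoic anhydride), CC(C)CC(=O)OC(=O)CC(C)C
Why: Acylation under nucleophilic catalysis by 4-(dimethylamino)pyridine should esterify both hydroxyls, which installs the target's primary isovalerate and turns the benzylic oxygen into a carboxylate leaving group without any demand for chemoselectivity.

Step 9
Reactants: 18 bis(isovalerate)
Product: 19 (+)-9'-isovaleroxylariciresinol, [(2S,3R,4R)-2-(4-hydroxy-3-methoxyphenyl)-4-[(4-hydroxy-3-methoxyphenyl)methyl]oxolan-3-yl]methyl 3-methylbutanoate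
Conditions: H2 (1 atm), 10% Pd/C, EtOAc, rt; followed closely and stopped when the benzylic ester is consumed
Reagents that add atoms: none
Why: Palladium-catalysed hydrogenolysis should cleave the two aryl benzyl ethers and the benzylic C–O bond of the secondary ester, since benzylic carboxylates (the para-hydroxybenzylic one formed after debenzylation in particular) are cleaved much faster than the dialkyl benzylic ether C2–O1, while the primary isovalerate and C2, C3 and C4 are untouched.

Compound list
1 | furfural | O=Cc1ccco1 | starting material
2 | furfural endoperoxide (2,3,7-trioxabicyclo[2.2.1]hept-5-ene-1-carbaldehyde, not isolated) | O=CC12C=CC(OO1)O2 | intermediate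
3 | 5-hydroxy-2(5H)-furanone (racemic) | OC1OC(=O)C=C1 | intermediate
4 | (+)-menthol, (1S,2R,5S) | CC(C)[C@H]1CC[C@H](C)C[C@@H]1O | starting material
5 | (5R)-5-(d-menthyloxy)-2(5H)-furanone (acetal epimer, not isolated) | CC(C)[C@H]1CC[C@H](C)C[C@@H]1O[C@H]1C=CC(=O)O1 | intermediate
6 | (5S)-5-(d-menthyloxy)-2(5H)-furanone | CC(C)[C@H]1CC[C@H](C)C[C@@H]1O[C@@H]1C=CC(=O)O1 | intermediate
7 | O-benzylvanillin | COc1cc(C=O)ccc1OCc1ccccc1 | starting material
8 | (trimethylsilyl)methanol | C[Si](C)(C)CO | starting material
9 | racemic α-chloro (trimethylsilyl)methyl ether of O-benzylvanillin | COc1cc(C(Cl)OC[Si](C)(C)C)ccc1OCc1ccccc1 | intermediate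
10 | aryl carbonyl ylide (not isolated) | COc1cc(C=[O+][CH2-])ccc1OCc1ccccc1 | intermediate
11 | cycloadduct, (3S,3aR,6S,6aS) cis-fused aryl oxolane lactone menthyl acetal | CC(C)[C@H]1CC[C@H](C)C[C@@H]1O[C@@H]2[C@H]3CO[C@H](c4ccc(OCc5ccccc5)c(OC)c4)[C@H]3C(=O)O2 | intermediate
12 | cis-fused lactol, (3aR,6S,6aS), both C3 anomers | OC1[C@H]2CO[C@H](c3ccc(OCc4ccccc4)c(OC)c3)[C@H]2C(=O)O1 | intermediate
13 | 1-(benzyloxy)-4-bromo-2-methoxybenzene | COc1cc(Br)ccc1OCc1ccccc1 | starting material
14 | 4-(benzyloxy)-3-methoxyphenylmagnesium bromide (not isolated) | COc1cc([Mg]Br)ccc1OCc1ccccc1 | intermediate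
15 | hydroxy acid, (2S,3S,4R)-2-aryl-4-[aryl(hydroxy)methyl]oxolane-3-carboxylic acid, aryl = 4-(benzyloxy)-3-methoxyphenyl, both carbinol epimers (not isolated) | COc1cc(C(O)[C@H]2CO[C@H](c3ccc(OCc4ccccc4)c(OC)c3)[C@H]2C(=O)O)ccc1OCc1ccccc1 | intermediate
16 | γ-aryl lactone, (3aR,6S,6aS), both C3 epimers | COc1cc(C2[C@H]3CO[C@H](c4ccc(OCc5ccccc5)c(OC)c4)[C@H]3C(=O)O2)ccc1OCc1ccccc1 | intermediate
17 | diol, (2S,3R,4R), both carbinol epimers | COc1cc(C(O)[C@H]2CO[C@H](c3ccc(OCc4ccccc4)c(OC)c3)[C@H]2CO)ccc1OCc1ccccc1 | intermediate
18 | bis(isovalerate) of 17, (2S,3R,4R), both benzylic epimers | COc1cc(C(OC(=O)CC(C)C)[C@H]2CO[C@H](c3ccc(OCc4ccccc4)c(OC)c3)[C@H]2COC(=O)CC(C)C)ccc1OCc1ccccc1 | intermediate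
19 | (+)-9'-isovaleroxylariciresinol, (2S,3R,4R) | COc1cc(C[C@H]2CO[C@H](c3ccc(O)c(OC)c3)[C@H]2COC(=O)CC(C)C)ccc1O | target

Total step count: 9. Longest linear sequence: 8 steps (1, 2, 4, 5, 6, 7, 8, 9); step 3 is a one-step side branch.

Steps most likely to fail

Step 4. The exo preference at C2 rests on sterics alone, so the aryl terminus may add partly in the endo sense and give a mixture at C2; the ylide may also be lost to self-reaction. The fallback replaces kinetic control at C2 by thermodynamic control. It sets out from 6 and 9, which are combined as in step 4 without regard to the exo/endo outcome. The C2-epimeric endo-aryl cycloadduct F1 formed beside 11 is not separated. A catalytic amount of CF3SO3H in CH2Cl2 at 0 °C should open the C2–O1 bond reversibly to the 4-benzyloxy-3-methoxybenzyl cation and reclose it on the convex face, as in the acid epimerization of 2-aryltetrahydrofuran lignans. C3 and C4 are fixed by the cis ring fusion and the acetal carbon is of no consequence. The mixture should converge on 11, where the route is rejoined.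

Step 5. Hydrolysis of the deactivated, acylal-type acetal may be slower than acid-induced damage to the electron-rich C2–O1 benzylic ether. The fallback removes the auxiliary by acyl cleavage instead of acetal ionization. It sets out from 11: LiOH (1.05 equiv) in THF–H2O at 0 °C saponifies the lactone, and the menthyl hemiacetal so released collapses to the lithium aldehyde carboxylate F2 and menthol. The exposure is kept short and cold to spare the C4 α-centre. Acidification to pH 3 at 0 °C closes F2 to lactol 12, where the route is rejoined.

Step 9. Over-reduction is the risk: once the ring-A phenol is free, the C2–O1 benzylic ether may be hydrogenolysed before the benzylic ester is fully cleaved, opening the oxolane. The fallback removes the benzylic oxygen with hydride instead of hydrogen on palladium. It sets out from 18: a brief hydrogenolysis (H2, 10% Pd/C, EtOAc, rt, stopped as soon as the aryl benzyl ethers are gone) gives the bis-phenol bis(isovalerate) F3. NaBH4 with NaHCO3 in THF–H2O at 0 °C should then induce 1,6-elimination of isovalerate from the para-hydroxybenzylic ester to the ring-B para-quinone methide F4, which takes up hydride at the exocyclic carbon. The oxolane ether is a far poorer leaving group and the primary ester is inert to NaBH4 at 0 °C. The product is 19 itself.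

Further compounds
F1 | step 4 | (3S,3aR,6R,6aS) C2-epimeric (endo-aryl) cycloadduct | CC(C)[C@H]1CC[C@H](C)C[C@@H]1O[C@@H]2[C@H]3CO[C@@H](c4ccc(OCc5ccccc5)c(OC)c4)[C@H]3C(=O)O2
F2 | step 5 | lithium (2S,3S,4R)-2-[4-(benzyloxy)-3-methoxyphenyl]-4-formyloxolane-3-carboxylate | O=C[C@H]1CO[C@H](c2ccc(OCc3ccccc3)c(OC)c2)[C@H]1C(=O)[O-].[Li+]
F3 | step 9 | bis-phenol bis(isovalerate) (18 without its two benzyl groups) | COc1cc(C(OC(=O)CC(C)C)[C@H]2CO[C@H](c3ccc(O)c(OC)c3)[C@H]2COC(=O)CC(C)C)ccc1O
F4 | step 9 | ring-B para-quinone methide (oxolane stereocentres unchanged) | COC1=CC(=C[C@H]2CO[C@H](c3ccc(O)c(OC)c3)[C@H]2COC(=O)CC(C)C)C=CC1=O
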